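**Plan**

1. Locants: side chain C1' (benzylic) to C13' (CH2OH); ring C1 carries CO2H. Retrosynthetic cuts, in order: the three benzyl–O bonds; the ring C1–CO2H bond (formylation, oxidation); the chain bond C4'–C5' together with the acetyl–O bond (one operation); the oxetane bonds C4'–O and C3'–C4' (ylide CH2); the aryl–C1' bond (aryl Grignard plus epichlorohydrin).
2. Enabling feature: the acetoxy oxygen on C2' stands 1,3 to C4', so O–C2'–C3'–C4' can be closed as an oxetane ring. Its strained C4'–O bond is the electrophile for a C5' nucleophile, and the oxygen that leaves is the one the target carries as acetate.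
3. Forward: the resorcinol ring is bought. Aryl–C1' is made first, then the temporary oxetane is closed, then the C9 chain is joined at C4'–C5' with in-flask acetylation of the C2' alkoxide (three components). The carboxyl carbon is then put on ring C1 and the benzyl groups are removed.
4. Protecting logic: the C2' oxygen is never free beside a ring carboxyl derivative, so the dihydroisocoumarin lactone cannot form. Benzyl on both phenols and on O-13' leaves in the last step without touching the acetate.
5. Stereochemistry: the only stereocentre, C2', comes from (S)-epichlorohydrin and none of its bonds is broken afterwards. The descriptor changes from S to R only through CIP ranking.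

Key step: step 4

Remark: 1,3-bis(benzyloxy)-5-bromobenzene is taken as a catalogue compound (otherwise one step from 5-bromoresorcinol and benzyl bromide).

**Route**

Step 1
Reactants: 1 1,3-bis(benzyloxy)-5-bromobenzene; 2 (S)-epichlorohydrin
Product: 4 (S)-1-[3,5-bis(benzyloxy)phenyl]-3-chloropropan-2-ol, via aryl Grignard reagent 3 (not isolated)
Conditions: Mg, THF, rt → 40 °C; then CuI (10 mol %), 2, THF, −40 → 0 °C; 1 M HCl work-up
Reagents that add atoms: magnesium, [Mg] (present in intermediate 3 only)
Why: Copper-catalysed Grignard opening of the epoxide of epichlorohydrin at its terminal CH2 should give the chlorohydrin without touching C2, and isolating the chlorohydrin excludes material from direct chloride displacement, which would erode the enantiomeric purity.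

Step 2
Reactants: 4 (S)-1-[3,5-bis(benzyloxy)phenyl]-3-chloropropan-2-ol
Product: 6 (S)-2-[3,5-bis(benzyloxy)benzyl]oxetane, via epoxide 5 (not isolated)
Conditions: Me3S(O)I (3 equiv), KOt-Bu (4 equiv), t-BuOH, 70 °C
Reagents that add atoms: trimethylsulfoxonium iodide, C[S+](C)(C)=O.[I-] (supplies the CH2 that becomes C4')
Why: KOt-Bu should close the chlorohydrin to the epoxide (intramolecular Williamson reaction), and dimethylsulfoxonium methylide then opens it at CH2 and the γ-alkoxide displaces DMSO (4-exo-tet), a Corey–Chaykovsky-type ring expansion in which the C2'–O bond is never broken, so the configuration is kept.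

Step 3
Reactants: 7 9-bromononan-1-ol
Product: 8 benzyl 9-bromononyl ether
Conditions: BnOC(=NH)CCl3 (1.3 equiv), TfOH (5 mol %), CH2Cl2/cyclohexane, 0 °C → rt
Reagents that add atoms: benzyl 2,2,2-trichloroacetimidate, N=C(OCc1ccccc1)C(Cl)(Cl)Cl
Why: Acid-catalysed O-benzylation with the trichloroacetimidate avoids the base that would cyclise or eliminate a bromo alkoxide.

Step 4
Reactants: 8 benzyl 9-bromononyl ether; 6 (S)-2-[3,5-bis(benzyloxy)benzyl]oxetane
Product: 11 (R)-1-[3,5-bis(benzyloxy)phenyl]-13-(benzyloxy)tridecan-2-yl acetate, via alkyl Grignard reagent 9 (not isolated), via bromomagnesium alkoxide 10 (not isolated)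
Conditions: Mg (I2 cat.), THF, 40 °C; then 6, CuI (10 mol %), THF, −20 → 45 °C; then Ac2O (excess), DMAP (cat.), 0 °C → rt
Reagents that add atoms: acetic anhydride, CC(=O)OC(C)=O; magnesium, [Mg] (present in intermediates 9 and 10 only)
Why: Transmetalation of 9 to copper gives an alkylcuprate that attacks the Mg(II)-coordinated oxetane of 6 in an SN2 fashion at the unsubstituted ring carbon C4', so that about 25 kcal/mol of ring strain pays for a C(sp3)–C(sp3) bond at a plain methylene and the ring oxygen is left on C2' as alkoxide 10, which acetic anhydride then captures. The closest known reaction type is the copper-catalysed Grignard opening of oxetanes and epoxides followed by in-flask acylation of the metal alkoxide. No ring is closed; the four-membered ring O–C2'–C3'–C4' is opened, with the C4'–O bond as the only bond broken. No new stereocentre arises and the one at C2' is not touched, so the (S)-oxetane should give the (R)-acetate only through the change in CIP ranking. The step needs attack at C4' and not at C2', which the primary versus secondary, β-branched character of the two carbons secures, and it needs acylation of one oxygen only, which is secured because the only alkoxide in the flask is the C2' one while the chain-end oxygen is a benzyl ether. A strong Lewis acid is left out on purpose, since the electron-rich ring could otherwise attack the activated oxetane in a Friedel–Crafts sense; bromide opening by MgBr2, if it competes, gives a γ-bromo alkoxide that the same copper catalyst should couple with 9 to the same product.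

Step 5
Reactants: 11 (R)-1-[3,5-bis(benzyloxy)phenyl]-13-(benzyloxy)tridecan-2-yl acetate
Product: 12 (R)-1-[3,5-bis(benzyloxy)-2-formylphenyl]-13-(benzyloxy)tridecan-2-yl acetate
Conditions: POCl3 (2 equiv), DMF, 0 → 50 °C; then ice-water, aq. NaOAc
Reagents that add atoms: N,N-dimethylformamide, CN(C)C=O (formyl carbon); water, O (formyl oxygen, on hydrolysis of the iminium salt)
Why: Vilsmeier–Haack formylation of a 5-alkylresorcinol diether should go to the ring position para to one benzyloxy group and ortho to the alkyl chain (C2 and C6 are equivalent) in preference to the position between the two benzyloxy groups, and acetate and benzyl ethers tolerate the reagent.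

Step 6
Reactants: 12 (R)-1-[3,5-bis(benzyloxy)-2-formylphenyl]-13-(benzyloxy)tridecan-2-yl acetate
Product: 13 2-[(R)-2-acetoxy-13-(benzyloxy)tridecyl]-4,6-bis(benzyloxy)benzoic acid
Conditions: NaClO2, NaH2PO4, 2-methyl-2-butene (excess), t-BuOH/THF/H2O, 0 °C → rt
Reagents that add atoms: sodium chlorite, [Na+].[O-]Cl=O
Why: Pinnick oxidation takes the hindered, electron-rich aldehyde to the acid under buffered conditions that leave acetate and benzyl ethers alone, the alkene scavenger removing HOCl before it can chlorinate the ring.

Step 7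
Reactants: 13 2-[(R)-2-acetoxy-13-(benzyloxy)tridecyl]-4,6-bis(benzyloxy)benzoic acid
Product: 14 2-[(R)-2-acetoxy-13-hydroxytridecyl]-4,6-dihydroxybenzoic acid (target, CNP0361881.1)
Conditions: H2 (1 atm), 10 % Pd/C, EtOAc, rt
Reagents that add atoms: none
Why: Catalytic hydrogenolysis should cleave the two aryl benzyl ethers and the alkyl benzyl ether under neutral conditions in which the secondary acetate, the free acid and the stereocentre are inert.

**Compound list**

1 | 1,3-bis(benzyloxy)-5-bromobenzene | Brc1cc(OCc2ccccc2)cc(OCc2ccccc2)c1 | starting material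
2 | (S)-epichlorohydrin | ClC[C@@H]1CO1 | starting material
3 | [3,5-bis(benzyloxy)phenyl]magnesium bromide | Br[Mg]c1cc(OCc2ccccc2)cc(OCc2ccccc2)c1 | intermediate
4 | (S)-1-[3,5-bis(benzyloxy)phenyl]-3-chloropropan-2-ol | O[C@H](CCl)Cc1cc(OCc2ccccc2)cc(OCc2ccccc2)c1 | intermediate
5 | (S)-2-[3,5-bis(benzyloxy)benzyl]oxirane | C1O[C@H]1Cc1cc(OCc2ccccc2)cc(OCc2ccccc2)c1 | intermediate
6 | (S)-2-[3,5-bis(benzyloxy)benzyl]oxetane | C1CO[C@H]1Cc1cc(OCc2ccccc2)cc(OCc2ccccc2)c1 | intermediate
7 | 9-bromononan-1-ol | OCCCCCCCCCBr | starting material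
8 | benzyl 9-bromononyl ether | BrCCCCCCCCCOCc1ccccc1 | intermediate
9 | [9-(benzyloxy)nonyl]magnesium bromide | Br[Mg]CCCCCCCCCOCc1ccccc1 | intermediate
10 | bromomagnesium (R)-1-[3,5-bis(benzyloxy)phenyl]-13-(benzyloxy)tridecan-2-olate | Br[Mg]O[C@H](CCCCCCCCCCCOCc1ccccc1)Cc1cc(OCc2ccccc2)cc(OCc2ccccc2)c1 | intermediate
11 | (R)-1-[3,5-bis(benzyloxy)phenyl]-13-(benzyloxy)tridecan-2-yl acetate | CC(=O)O[C@H](CCCCCCCCCCCOCc1ccccc1)Cc1cc(OCc2ccccc2)cc(OCc2ccccc2)c1 | intermediate
12 | (R)-1-[3,5-bis(benzyloxy)-2-formylphenyl]-13-(benzyloxy)tridecan-2-yl acetate | CC(=O)O[C@H](CCCCCCCCCCCOCc1ccccc1)Cc1cc(OCc2ccccc2)cc(OCc2ccccc2)c1C=O | intermediate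
13 | 2-[(R)-2-acetoxy-13-(benzyloxy)tridecyl]-4,6-bis(benzyloxy)benzoic acid | CC(=O)O[C@H](CCCCCCCCCCCOCc1ccccc1)Cc1cc(OCc2ccccc2)cc(OCc2ccccc2)c1C(=O)O | intermediate
14 | 2-[(R)-2-acetoxy-13-hydroxytridecyl]-4,6-dihydroxybenzoic acid | CC(=O)O[C@H](CCCCCCCCCCCO)Cc1cc(O)cc(O)c1C(=O)O | target

**Count**

Total steps: 7. Longest linear sequence: 6 (steps 1, 2, 4, 5, 6, 7); step 3 is a one-step side branch.

**Steps most likely to fail, with fallbacks**

Step 4. What may go wrong: ring opening of the 2-substituted oxetane may be slow, so that halide opening without subsequent coupling, attack of the electron-rich ring on the metal-bound oxetane, or decay of the organocopper species at the temperature needed takes over; acylation of the hindered magnesium alkoxide may also be incomplete. The fallback makes C4'–C5' as an alkene by cross-metathesis and sets out from 4. K2CO3 in MeOH should give epoxide 5, isolated this time. Vinylmagnesium bromide with CuI (THF, −30 °C) should open 5 at its CH2 to give (R)-1-[3,5-bis(benzyloxy)phenyl]pent-4-en-2-ol F1, and Ac2O/pyridine/DMAP should give (R)-1-[3,5-bis(benzyloxy)phenyl]pent-4-en-2-yl acetate F2. Cross-metathesis of F2 with an excess of benzyl dec-9-enyl ether F3 (from commercial dec-9-en-1-ol, NaH, BnBr) with a second-generation Ru-benzylidene catalyst (CH2Cl2, 40 °C) should give (R,E)-1-[3,5-bis(benzyloxy)phenyl]-13-(benzyloxy)tridec-4-en-2-yl acetate F4, as an E/Z mixture of no consequence. Diimide (TsNHNH2, NaOAc, DME/H2O, reflux) should saturate C4'=C5' without touching the benzyl ethers, and the fallback comes back to the route at 11.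

Step 5. What may go wrong: poor site selectivity between the wanted ring position next to the chain and the position between the two benzyloxy groups, stalling at the hindered site beside the branched chain, or acid-induced loss of a benzyl ether on warming. The fallback replaces formylation and oxidation by halogenation and carbonylation and sets out from 11. NBS (MeCN, 0 °C) should brominate para to a benzyloxy group at low temperature and without acid to give (R)-1-[3,5-bis(benzyloxy)-2-bromophenyl]-13-(benzyloxy)tridecan-2-yl acetate F5. Palladium-catalysed benzyloxycarbonylation (Pd(OAc)2, Xantphos, CO, BnOH, Et3N, toluene, 100 °C) should give benzyl 2-[(R)-2-acetoxy-13-(benzyloxy)tridecyl]-4,6-bis(benzyloxy)benzoate F6. Hydrogenolysis under the conditions of step 7 then removes four benzyl groups, and the fallback comes back to the route at 14, bypassing 12 and 13.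

Step 2. What may go wrong: base-induced isomerisation of the benzyl-substituted epoxide to the cinnamyl-type allylic alcohol (benzylic deprotonation and β-elimination), or incomplete 4-exo closure in hot alkoxide. The fallback builds the oxetane by a 1,3-diol/Williamson sequence and sets out from 4. K2CO3 in MeOH should give epoxide 5, isolated this time. (Isopropoxydimethylsilyl)methylmagnesium chloride with CuI should open 5 at its CH2 to give (S)-1-[3,5-bis(benzyloxy)phenyl]-4-[isopropoxy(dimethyl)silyl]butan-2-ol F7. Tamao oxidation (H2O2, KF, KHCO3, THF/MeOH) should give (S)-4-[3,5-bis(benzyloxy)phenyl]butane-1,3-diol F8. Primary-selective tosylation (TsCl, Et3N, Bu2SnO cat.) should give (S)-4-[3,5-bis(benzyloxy)phenyl]-3-hydroxybutyl 4-methylbenzenesulfonate F9, and KOt-Bu in THF should close the ring by attack of the C2' alkoxide on C4', so that the C2'–O bond and the configuration are kept. The fallback comes back to the route at 6.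

**Further compounds**

F1 | step 4 | (R)-1-[3,5-bis(benzyloxy)phenyl]pent-4-en-2-ol | O[C@H](CC=C)Cc1cc(OCc2ccccc2)cc(OCc2ccccc2)c1
F2 | step 4 | (R)-1-[3,5-bis(benzyloxy)phenyl]pent-4-en-2-yl acetate | CC(=O)O[C@H](CC=C)Cc1cc(OCc2ccccc2)cc(OCc2ccccc2)c1
F3 | step 4 | benzyl dec-9-enyl ether | C=CCCCCCCCCOCc1ccccc1
F4 | step 4 | (R,E)-1-[3,5-bis(benzyloxy)phenyl]-13-(benzyloxy)tridec-4-en-2-yl acetate | CC(=O)O[C@H](C/C=C/CCCCCCCCOCc1ccccc1)Cc1cc(OCc2ccccc2)cc(OCc2ccccc2)c1
F5 | step 5 | (R)-1-[3,5-bis(benzyloxy)-2-bromophenyl]-13-(benzyloxy)tridecan-2-yl acetate | CC(=O)O[C@H](CCCCCCCCCCCOCc1ccccc1)Cc1cc(OCc2ccccc2)cc(OCc2ccccc2)c1Br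
F6 | step 5 | benzyl 2-[(R)-2-acetoxy-13-(benzyloxy)tridecyl]-4,6-bis(benzyloxy)benzoate | CC(=O)O[C@H](CCCCCCCCCCCOCc1ccccc1)Cc1cc(OCc2ccccc2)cc(OCc2ccccc2)c1C(=O)OCc1ccccc1
F7 | step 2 | (S)-1-[3,5-bis(benzyloxy)phenyl]-4-[isopropoxy(dimethyl)silyl]butan-2-ol | O[C@H](CC[Si](C)(C)OC(C)C)Cc1cc(OCc2ccccc2)cc(OCc2ccccc2)c1
F8 | step 2 | (S)-4-[3,5-bis(benzyloxy)phenyl]butane-1,3-diol | O[C@H](CCO)Cc1cc(OCc2ccccc2)cc(OCc2ccccc2)c1
F9 | step 2 | (S)-4-[3,5-bis(benzyloxy)phenyl]-3-hydroxybutyl 4-methylbenzenesulfonate | O[C@H](CCOS(=O)(=O)c1ccc(C)cc1)Cc1cc(OCc2ccccc2)cc(OCc2ccccc2)c1
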